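**Plan**
1. Numbering: ring O1, C2 (bears the chloroenyne chain, C1' = CHCl), C3–C7 (C7 bears C1'' = CHBr). Retrosynthetic cuts, in order: the enyne C3'=C4' (cross-metathesis); C1'–Cl and C1'–C2' (allylboration of a C2 aldehyde, then SN2 chloride); C4–Cl/C5–OH (SN2 opening of a C4–C5 cis-epoxide); last, the ring at C2–C3 together with O1–C2.
2. Enabling feature: O1 lies 1,3 to C5 across C7–C6, the C4/C5 chlorohydrin is the retron of a C4=C5 alkene, and C2 sits between O1 and C1', which can be a carbonyl. The oxepane is therefore the [2,3]-shift product of an oxonium ylide built from a 2-vinyloxetane (ring O1–C7–C6–C5, vinyl = C4=C3) and a carbene carbon C2 (ethyl diazoacetate).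
3. Forward order: (S)-epichlorohydrin + butyne → vinyl carbinol → E-alkene → trans-epoxide → cis-oxetane (4-exo) → bromide → three-atom ring expansion to the oxepene → iodolactone → epoxide → chlorohydrin → side chain.
4. Stereochemistry: C5 (sacrificial) from (S)-epichlorohydrin; C7 and C1'' from a reagent-controlled Shi epoxidation followed by one SN2 inversion each; C2 from the exo transition state of the ring expansion, relayed from C7 through the cis-oxetane; C4/C5 from carboxylate-directed iodolactonisation (face) and anti opening; C1' from a matched tartrate allylboration, then inversion by chloride; the Z-alkene from enyne cross-metathesis.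

Key step: step 7

Remark: the tartrate allylboronate of step 13 is taken as a reagent prepared separately by the standard one-pot procedure (allylmagnesium bromide, triisopropyl borate, diisopropyl (R,R)-tartrate); the silyl-capped enyne used in step 16 is made in step 15.

Step 1
Reactants: 1 (S)-epichlorohydrin; 2 but-1-yne
Product: 4 (2S)-1-chlorohept-4-yn-2-ol, via lithium but-1-ynide 3 (not isolated)
Conditions: 2, n-BuLi, THF, −78 °C; BF3·OEt2; then 1, −78 °C; aq. NH4Cl
Reagents that add atoms: none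
Why: BF3-promoted alkynylation of a terminal epoxide, in which the acetylide opens the activated oxirane at its CH2 terminus, so the stereocentre of 1 is untouched and becomes C5.

Step 2
Reactants: 4 (2S)-1-chlorohept-4-yn-2-ol
Product: 6 (3S)-oct-1-en-5-yn-3-ol, via alkynyl epoxide 5 (not isolated)
Conditions: Me3S+ I− (excess), n-BuLi, THF, −20 °C; then 4, −20 °C → rt; aq. NH4Cl
Reagents that add atoms: trimethylsulfonium iodide C[S+](C)C.[I-]
Why: Sulfonium-ylide one-carbon homologation of a terminal epoxide to an allylic alcohol: the alkoxide of 4 closes to 5, the methylide opens it at CH2 and a further ylide equivalent triggers loss of Me2S, all without touching the carbinol centre; the ylide carbon becomes C3.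

Step 3
Reactants: 6 (3S)-oct-1-en-5-yn-3-ol
Product: 7 (3S,5E)-octa-1,5-dien-3-ol
Conditions: Na, NH3 (l), THF, −78 → −33 °C; NH4Cl
Reagents that add atoms: none
Why: Dissolving-metal reduction of an internal alkyne should give the E-alkene through the trans vinyl anion, while the allylic alkoxide and the terminal alkene are inert.

Step 4
Reactants: 7 (3S,5E)-octa-1,5-dien-3-ol
Product: 8 (2S)-1-[(2S,3S)-3-ethyloxiran-2-yl]but-3-en-2-ol
Conditions: L-fructose-derived (ent-)Shi ketone (0.3 equiv), KHSO5 (as 2KHSO5·KHSO4·K2SO4), K2CO3, Bu4NHSO4, MeCN/CH2(OMe)2/aq. borate buffer (pH ≈ 10.5), 0 °C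
Reagents that add atoms: potassium peroxymonosulfate [K+].[O-]S(=O)(=O)OO
Why: Shi epoxidation: the chiral dioxirane attacks the electron-rich trans-disubstituted alkene in preference to the monosubstituted allylic-alcohol alkene, and the spiro transition state of the L-fructose-derived catalyst should give the (S,S)-epoxide by reagent control, setting the precursors of C7 and C1''.

Step 5
Reactants: 8 (2S)-1-[(2S,3S)-3-ethyloxiran-2-yl]but-3-en-2-ol
Product: 9 (1S)-1-[(2R,4S)-4-ethenyloxetan-2-yl]propan-1-ol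
Conditions: KOH, DMSO/H2O (3:1), 90 °C
Reagents that add atoms: none
Why: Base-mediated 4-exo-tet cyclisation of a trans-3,4-epoxy alcohol (oxetane formation in aqueous DMSO): the C5 alkoxide attacks C7 with inversion and frees the C1'' hydroxyl, 5-endo attack at C1'' being stereoelectronically disfavoured, so the (S) carbinol and the inverted C7 place the vinyl and 1-hydroxypropyl groups cis on the oxetane.

Step 6
Reactants: 9 (1S)-1-[(2R,4S)-4-ethenyloxetan-2-yl]propan-1-ol
Product: 10 (2R,4S)-2-[(1R)-1-bromopropyl]-4-ethenyloxetane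
Conditions: CBr4, P(n-C8H17)3, pyridine, toluene, 0 → 60 °C
Reagents that add atoms: carbon tetrabromide BrC(Br)(Br)Br
Why: Appel bromination: SN2 displacement of the alkoxyphosphonium inverts C1'' to R, and the buffered neutral medium should spare the oxetane, whose oxygen cannot participate because the bicyclic oxonium would be too strained.

Step 7
Reactants: 10 (2R,4S)-2-[(1R)-1-bromopropyl]-4-ethenyloxetane; 11 ethyl diazoacetate
Product: 13 ethyl (2R,7R)-7-[(1R)-1-bromopropyl]-2,3,6,7-tetrahydrooxepine-2-carboxylate, via oxetanium ylide 12 (not isolated)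
Conditions: Cu(CF3COCHCOCF3)2 (5 mol %), CH2Cl2, reflux, slow addition of 11 (3 equiv) by syringe pump
Reagents that add atoms: none
Why: The copper carbenoid from 11 is captured by the Lewis-basic, tied-back oxetane oxygen to give oxonium ylide 12, in which only the invertomer with the ylide carbon (future C2) syn to the C5 vinyl group can reach the vinyl terminus (future C3); a suprafacial [2,3]-sigmatropic shift through a five-membered envelope transition state then forms C2–C3, breaks the allylic O1–C5 bond and moves the double bond to C4=C5, driven by release of the oxetane strain. The closest known reaction type is the copper-catalysed [2,3] ring expansion of oxonium ylides generated intermolecularly from diazo esters and 2-vinyl cyclic ethers (vinyloxiranes, vinyloxetanes), with the ring expansion of 2-alkenylazetidinium ylides to azepines as the nitrogen analogue. The only ring closed is the oxepene, by a three-atom ring expansion (four-membered to seven-membered) whose ring-closing bond is C2–C3 and whose ring alkene is necessarily Z. The new stereocentre C2 is controlled by C7 through the cis-2,4-disubstituted oxetane: in the bicyclic transition state the ester must sit exo, because the endo position collides with the syn 1-bromopropyl group on C7, and this arrangement leads to the 2,7-trans (2R,7R) ester, while C5, which only oriented the vinyl group, is erased. The step needs ylide formation at oxygen to outrun cyclopropanation of the vinyl group, carbene dimerisation and the [1,2]-shift to a tetrahydrofuran; this should be secured by the electrophilic Cu(CF3COCHCOCF3)2, the only modestly nucleophilic monosubstituted alkene, slow addition of 11, and reversible ylide formation feeding the one invertomer that has the concerted [2,3] path.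

Step 8
Reactants: 13 ethyl (2R,7R)-7-[(1R)-1-bromopropyl]-2,3,6,7-tetrahydrooxepine-2-carboxylate
Product: 15 (2R,4R,5R,7R)-7-[(1R)-1-bromopropyl]-4-hydroxy-5-iodooxepane-2-carboxylic acid 2,4-lactone, via lithium carboxylate 14 (not isolated)
Conditions: LiOH, THF/H2O, 0 °C; then NaHCO3, I2, KI, 0 °C → rt, dark
Reagents that add atoms: lithium hydroxide [Li+].[OH-]; iodine II
Why: Saponification followed by iodolactonisation: the C2 carboxylate can reach the alkene only from its own face and closes the γ-lactone at C4 (five-membered over six-membered mode), so iodine ends up anti at C5 and the face of the later C5 oxygen is set by C2.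

Step 9
Reactants: 15 iodolactone
Product: 16 methyl (2R,4R,5S,7R)-7-[(1R)-1-bromopropyl]-4,5-epoxyoxepane-2-carboxylate
Conditions: K2CO3, MeOH, 0 °C
Reagents that add atoms: methanol CO
Why: Methanolysis of the lactone frees the C4 alkoxide, which displaces the anti C5 iodide (intramolecular Williamson reaction) to give the epoxide on the same face as the ester.

Step 10
Reactants: 16 methyl (2R,4R,5S,7R)-7-[(1R)-1-bromopropyl]-4,5-epoxyoxepane-2-carboxylate
Product: 18 methyl (2R,4S,5S,7R)-7-[(1R)-1-bromopropyl]-4-chloro-5-hydroxyoxepane-2-carboxylate, via trimethylsilyl ether 17 (not isolated)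
Conditions: Me3SiCl, PPh3 (cat.), CH2Cl2, −20 °C → rt; then citric acid, MeOH, 0 °C
Reagents that add atoms: chlorotrimethylsilane C[Si](C)(C)Cl
Why: Phosphine-catalysed silyl chloride opening of an epoxide (SN2, non-chelating): chloride must enter anti to the epoxide, and on that face the approach to C5 is 1,3-syn to the 1-bromopropyl group on C7 whereas C4 is flanked only by C2–H, so attack at C4 with inversion should give Cl at C4 and OH at C5 in the trans arrangement of the target.

Step 11
Reactants: 18 methyl (2R,4S,5S,7R)-7-[(1R)-1-bromopropyl]-4-chloro-5-hydroxyoxepane-2-carboxylate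
Product: 19 methyl (2R,4S,5S,7R)-7-[(1R)-1-bromopropyl]-5-[(tert-butyldimethylsilyl)oxy]-4-chlorooxepane-2-carboxylate
Conditions: t-BuMe2SiOSO2CF3, 2,6-lutidine, CH2Cl2, −78 → 0 °C
Reagents that add atoms: tert-butyldimethylsilyl triflate CC(C)(C)[Si](C)(C)OS(=O)(=O)C(F)(F)F
Why: Silylation of the secondary alcohol under non-nucleophilic base blocks C5–OH before it can lactonise onto the cis ester and keeps it out of the later chlorination.

Step 12
Reactants: 19 silyl ether ester
Product: 20 (2R,4S,5S,7R)-7-[(1R)-1-bromopropyl]-5-[(tert-butyldimethylsilyl)oxy]-4-chlorooxepane-2-carbaldehyde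
Conditions: i-Bu2AlH, CH2Cl2, −78 °C; aq. KNaC4H4O6
Reagents that add atoms: none
Why: Partial reduction of an α-alkoxy ester, whose chelated tetrahedral aluminate survives at −78 °C and releases the aldehyde only on work-up; the alkyl halides are inert.

Step 13
Reactants: 20 aldehyde
Product: 21 (1S)-1-[(2R,4S,5S,7R)-7-[(1R)-1-bromopropyl]-5-[(tert-butyldimethylsilyl)oxy]-4-chlorooxepan-2-yl]but-3-en-1-ol
Conditions: diisopropyl (4R,5R)-2-allyl-1,3,2-dioxaborolane-4,5-dicarboxylate, 4 Å molecular sieves, toluene, −78 °C; aq. NaHCO3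
Reagents that add atoms: diisopropyl (4R,5R)-2-allyl-1,3,2-dioxaborolane-4,5-dicarboxylate C=CCB1O[C@@H](C(=O)OC(C)C)[C@H](C(=O)OC(C)C)O1
Why: Roush asymmetric allylboration through a closed chair transition state: the (R,R)-tartrate reagent delivers allyl to the Si face, which coincides with the Felkin/Cornforth preference of this α-alkoxy aldehyde (matched pair), giving the 1,2-anti (1'S) alcohol.

Step 14
Reactants: 21 homoallylic alcohol
Product: 22 (2R,4S,5S,7R)-7-[(1R)-1-bromopropyl]-5-[(tert-butyldimethylsilyl)oxy]-4-chloro-2-[(1R)-1-chlorobut-3-en-1-yl]oxepane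
Conditions: CCl4, P(n-C8H17)3, toluene, 70 °C
Reagents that add atoms: carbon tetrachloride ClC(Cl)(Cl)Cl
Why: Appel chlorination: SN2 displacement of the alkoxyphosphonium by chloride inverts C1' to the R configuration of the target, a transformation with close precedent next to medium-ring ethers.

Step 15
Reactants: 23 ethynyltri(propan-2-yl)silane; 24 bromoethene
Product: 25 (but-3-en-1-yn-1-yl)tri(propan-2-yl)silane
Conditions: PdCl2(PPh3)2 (cat.), CuI (cat.), Et2NH, THF, 0 °C → rt
Reagents that add atoms: none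
Why: Sonogashira coupling of a terminal alkyne with a vinyl bromide gives the conjugated enyne.

Step 16
Reactants: 22 dichloride; 25 (but-3-en-1-yn-1-yl)tri(propan-2-yl)silane
Product: 26 {(3Z,6R)-6-[(2R,4S,5S,7R)-7-[(1R)-1-bromopropyl]-5-[(tert-butyldimethylsilyl)oxy]-4-chlorooxepan-2-yl]-6-chlorohex-3-en-1-yn-1-yl}tri(propan-2-yl)silane
Conditions: 25 (3 equiv), second-generation Grubbs catalyst (H2IMes)(PCy3)Cl2Ru=CHPh (10 mol %), benzene, 70 °C
Reagents that add atoms: none
Why: Olefin cross-metathesis of a terminal alkene with a silyl-capped conjugated enyne, a pairing known to favour the Z-enyne, with the bulky silyl group keeping the alkyne out of enyne metathesis.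

Step 17
Reactants: 26 silyl-protected enyne
Product: 27 (2R,4S,5S,7R)-2-[(1R)-1-bromopropyl]-5-chloro-7-[(1R,3Z)-1-chlorohex-3-en-5-yn-1-yl]oxepan-4-ol (CNP0327575.1)
Conditions: Bu4NF, AcOH, THF, 0 °C → rt
Reagents that add atoms: none
Why: Fluoride-mediated desilylation removes the alkynyl and the O-silyl groups in one operation, the acetic acid buffer keeping the liberated C5 alkoxide protonated so that it neither closes back onto C4–Cl nor promotes elimination of the secondary halides.

**Compound list**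
1 | (S)-epichlorohydrin [(2S)-2-(chloromethyl)oxirane] | ClC[C@@H]1CO1 | starting material
2 | but-1-yne | CCC#C | starting material
3 | lithium but-1-yn-1-ide | [Li+].[C-]#CCC | intermediate
4 | (2S)-1-chlorohept-4-yn-2-ol | ClC[C@@H](O)CC#CCC | intermediate
5 | (2S)-2-(pent-2-yn-1-yl)oxirane | C1O[C@H]1CC#CCC | intermediate
6 | (3S)-oct-1-en-5-yn-3-ol | C=C[C@@H](O)CC#CCC | intermediate
7 | (3S,5E)-octa-1,5-dien-3-ol | C=C[C@@H](O)C/C=C/CC | intermediate
8 | (2S)-1-[(2S,3S)-3-ethyloxiran-2-yl]but-3-en-2-ol | C=C[C@@H](O)C[C@@H]1O[C@H]1CC | intermediate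
9 | (1S)-1-[(2R,4S)-4-ethenyloxetan-2-yl]propan-1-ol (cis-oxetane) | C=C[C@@H]1C[C@@H](O1)[C@@H](O)CC | intermediate
10 | (2R,4S)-2-[(1R)-1-bromopropyl]-4-ethenyloxetane | C=C[C@@H]1C[C@@H](O1)[C@H](Br)CC | intermediate
11 | ethyl diazoacetate | CCOC(=O)C=[N+]=[N-] | starting material
12 | oxetanium ylide (1-[(ethoxycarbonyl)methanidyl]oxetan-1-ium of 10) | CCOC(=O)[CH-][O+]1[C@H](C=C)C[C@@H]1[C@H](Br)CC | intermediate
13 | ethyl (2R,7R)-7-[(1R)-1-bromopropyl]-2,3,6,7-tetrahydrooxepine-2-carboxylate | CCOC(=O)[C@H]1CC=CC[C@H]([C@H](Br)CC)O1 | intermediate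
14 | lithium (2R,7R)-7-[(1R)-1-bromopropyl]-2,3,6,7-tetrahydrooxepine-2-carboxylate | [Li+].[O-]C(=O)[C@H]1CC=CC[C@H]([C@H](Br)CC)O1 | intermediate
15 | (2R,4R,5R,7R)-7-[(1R)-1-bromopropyl]-4-hydroxy-5-iodooxepane-2-carboxylic acid 2,4-lactone (γ-lactone bridging C2 and C4, iodine anti at C5) | O=C1O[C@@H]2C[C@H]1O[C@H](C[C@H]2I)[C@H](Br)CC | intermediate
16 | methyl (2R,4R,5S,7R)-7-[(1R)-1-bromopropyl]-4,5-epoxyoxepane-2-carboxylate (epoxide cis to the ester) | COC(=O)[C@H]1C[C@H]2O[C@H]2C[C@H]([C@H](Br)CC)O1 | intermediate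
17 | methyl (2R,4S,5S,7R)-7-[(1R)-1-bromopropyl]-4-chloro-5-[(trimethylsilyl)oxy]oxepane-2-carboxylate | COC(=O)[C@H]1C[C@H](Cl)[C@@H](O[Si](C)(C)C)C[C@H]([C@H](Br)CC)O1 | intermediate
18 | methyl (2R,4S,5S,7R)-7-[(1R)-1-bromopropyl]-4-chloro-5-hydroxyoxepane-2-carboxylate | COC(=O)[C@H]1C[C@H](Cl)[C@@H](O)C[C@H]([C@H](Br)CC)O1 | intermediate
19 | methyl (2R,4S,5S,7R)-7-[(1R)-1-bromopropyl]-5-[(tert-butyldimethylsilyl)oxy]-4-chlorooxepane-2-carboxylate | COC(=O)[C@H]1C[C@H](Cl)[C@@H](O[Si](C)(C)C(C)(C)C)C[C@H]([C@H](Br)CC)O1 | intermediate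
20 | (2R,4S,5S,7R)-7-[(1R)-1-bromopropyl]-5-[(tert-butyldimethylsilyl)oxy]-4-chlorooxepane-2-carbaldehyde | O=C[C@H]1C[C@H](Cl)[C@@H](O[Si](C)(C)C(C)(C)C)C[C@H]([C@H](Br)CC)O1 | intermediate
21 | (1S)-1-[(2R,4S,5S,7R)-7-[(1R)-1-bromopropyl]-5-[(tert-butyldimethylsilyl)oxy]-4-chlorooxepan-2-yl]but-3-en-1-ol | C=CC[C@H](O)[C@H]1C[C@H](Cl)[C@@H](O[Si](C)(C)C(C)(C)C)C[C@H]([C@H](Br)CC)O1 | intermediate
22 | (2R,4S,5S,7R)-7-[(1R)-1-bromopropyl]-5-[(tert-butyldimethylsilyl)oxy]-4-chloro-2-[(1R)-1-chlorobut-3-en-1-yl]oxepane | C=CC[C@@H](Cl)[C@H]1C[C@H](Cl)[C@@H](O[Si](C)(C)C(C)(C)C)C[C@H]([C@H](Br)CC)O1 | intermediate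
23 | ethynyltri(propan-2-yl)silane | C#C[Si](C(C)C)(C(C)C)C(C)C | starting material
24 | bromoethene (vinyl bromide) | C=CBr | starting material
25 | (but-3-en-1-yn-1-yl)tri(propan-2-yl)silane | C=CC#C[Si](C(C)C)(C(C)C)C(C)C | intermediate
26 | {(3Z,6R)-6-[(2R,4S,5S,7R)-7-[(1R)-1-bromopropyl]-5-[(tert-butyldimethylsilyl)oxy]-4-chlorooxepan-2-yl]-6-chlorohex-3-en-1-yn-1-yl}tri(propan-2-yl)silane | CC(C)[Si](C(C)C)(C(C)C)C#C/C=C\C[C@@H](Cl)[C@H]1C[C@H](Cl)[C@@H](O[Si](C)(C)C(C)(C)C)C[C@H]([C@H](Br)CC)O1 | intermediate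
27 | (2R,4S,5S,7R)-2-[(1R)-1-bromopropyl]-5-chloro-7-[(1R,3Z)-1-chlorohex-3-en-5-yn-1-yl]oxepan-4-ol | C#C/C=C\C[C@@H](Cl)[C@H]1C[C@H](Cl)[C@@H](O)C[C@H]([C@H](Br)CC)O1 | target

**Count**
Total steps: 17. Longest linear sequence: 16 steps (steps 1–14, 16, 17, from (S)-epichlorohydrin); step 15 is a one-step side branch.

**Steps most likely to fail**

1. Step 7. What may go wrong: the carbenoid may cyclopropanate the vinyl group or dimerise, the wrong ylide invertomer may undergo a [1,2]-shift to a tetrahydrofuran, or exo/endo control may be weak and erode the 2,7-trans selectivity. Fallback (ether formation, then ring-closing metathesis), setting out from 10 and returning at 13: Pd(PPh3)4 (zerovalent palladium) and acetic acid should open the vinyloxetane 1,4 through the π-allyl complex to give (2E,5R,6R)-6-bromo-5-hydroxyoct-2-en-1-yl acetate F1. Its secondary hydroxyl would be alkylated, with SN2 inversion and 2,6-di-tert-butyl-4-methylpyridine as acid scavenger, by ethyl (2S)-2-{[(trifluoromethyl)sulfonyl]oxy}pent-4-enoate F2 (from commercial ethyl (2S)-2-hydroxypent-4-enoate, (CF3SO2)2O, 2,6-lutidine), giving ethyl (2R)-2-{[(3R,4R,6E)-8-acetoxy-3-bromooct-6-en-4-yl]oxy}pent-4-enoate F3. Ring-closing metathesis of F3 with the second-generation Grubbs catalyst should then close the C4=C5 bond, expel allyl acetate and give 13, whose two ring stereocentres are carried in from F1 and F2.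

2. Step 10. What may go wrong: chloride may attack C5 instead of C4 (regiochemical leakage), or the freed C5 hydroxyl may lactonise onto the cis ester. Fallback (dihydroxylation with lactone differentiation, then SN2 chlorination), setting out from 13 and returning at 20: OsO4 (cat.)/N-methylmorpholine N-oxide dihydroxylation followed by acid-catalysed lactonisation; only the diol formed on the ester face can close the γ-lactone at C4, giving (2R,4R,5S,7R)-7-[(1R)-1-bromopropyl]-4,5-dihydroxyoxepane-2-carboxylic acid 2,4-lactone F4, separable from the unlactonised diol ester. Silylation (t-BuMe2SiOSO2CF3, 2,6-lutidine) gives its 5-O-tert-butyldimethylsilyl ether F5. Aminolysis with MeNH(OMe)·HCl/AlMe3 opens the lactone to (2R,4R,5S,7R)-7-[(1R)-1-bromopropyl]-5-[(tert-butyldimethylsilyl)oxy]-4-hydroxy-N-methoxy-N-methyloxepane-2-carboxamide F6. Appel chlorination (CCl4, P(n-C8H17)3) inverts C4 to give (2R,4S,5S,7R)-7-[(1R)-1-bromopropyl]-5-[(tert-butyldimethylsilyl)oxy]-4-chloro-N-methoxy-N-methyloxepane-2-carboxamide F7. i-Bu2AlH reduction of the amide then gives aldehyde 20.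

3. Step 16. What may go wrong: poor Z/E control, or enyne-metathesis side paths and catalyst deactivation by the conjugated enyne. Fallback (stepwise Z-iodoolefination and Sonogashira coupling, with chlorination moved to the end), setting out from 21 and returning at 26: Et3SiCl/imidazole gives the triethylsilyl ether F8 of 21. Ozonolysis (O3, then PPh3) gives (3S)-3-[(2R,4S,5S,7R)-7-[(1R)-1-bromopropyl]-5-[(tert-butyldimethylsilyl)oxy]-4-chlorooxepan-2-yl]-3-[(triethylsilyl)oxy]propanal F9. Stork–Zhao olefination (Ph3P+CH2I I−, NaN(SiMe3)2, THF, −78 °C) gives the (Z)-vinyl iodide F10. Sonogashira coupling with 23 (Pd(PPh3)4, CuI, Et2NH) gives the silylated (Z)-enyne triethylsilyl ether F11. Pyridinium p-toluenesulfonate in MeOH removes only the triethylsilyl group to give the (1'S)-alcohol F12, and Appel chlorination (CCl4, P(n-C8H17)3) with inversion gives 26.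

**Further compounds**
F1 | step 7 | (2E,5R,6R)-6-bromo-5-hydroxyoct-2-en-1-yl acetate | CC(=O)OC/C=C/C[C@@H](O)[C@H](Br)CC
F2 | step 7 | ethyl (2S)-2-{[(trifluoromethyl)sulfonyl]oxy}pent-4-enoate | CCOC(=O)[C@H](CC=C)OS(=O)(=O)C(F)(F)F
F3 | step 7 | ethyl (2R)-2-{[(3R,4R,6E)-8-acetoxy-3-bromooct-6-en-4-yl]oxy}pent-4-enoate | CCOC(=O)[C@@H](CC=C)O[C@H](C/C=C/COC(C)=O)[C@H](Br)CC
F4 | step 10 | (2R,4R,5S,7R)-7-[(1R)-1-bromopropyl]-4,5-dihydroxyoxepane-2-carboxylic acid 2,4-lactone | O=C1O[C@@H]2C[C@H]1O[C@H](C[C@@H]2O)[C@H](Br)CC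
F5 | step 10 | 5-O-tert-butyldimethylsilyl ether of F4 | O=C1O[C@@H]2C[C@H]1O[C@H](C[C@@H]2O[Si](C)(C)C(C)(C)C)[C@H](Br)CC
F6 | step 10 | (2R,4R,5S,7R)-7-[(1R)-1-bromopropyl]-5-[(tert-butyldimethylsilyl)oxy]-4-hydroxy-N-methoxy-N-methyloxepane-2-carboxamide | CON(C)C(=O)[C@H]1C[C@@H](O)[C@@H](O[Si](C)(C)C(C)(C)C)C[C@H]([C@H](Br)CC)O1
F7 | step 10 | (2R,4S,5S,7R)-7-[(1R)-1-bromopropyl]-5-[(tert-butyldimethylsilyl)oxy]-4-chloro-N-methoxy-N-methyloxepane-2-carboxamide | CON(C)C(=O)[C@H]1C[C@H](Cl)[C@@H](O[Si](C)(C)C(C)(C)C)C[C@H]([C@H](Br)CC)O1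
F8 | step 16 | triethylsilyl ether of 21 | C=CC[C@H](O[Si](CC)(CC)CC)[C@H]1C[C@H](Cl)[C@@H](O[Si](C)(C)C(C)(C)C)C[C@H]([C@H](Br)CC)O1
F9 | step 16 | (3S)-3-[(2R,4S,5S,7R)-7-[(1R)-1-bromopropyl]-5-[(tert-butyldimethylsilyl)oxy]-4-chlorooxepan-2-yl]-3-[(triethylsilyl)oxy]propanal | O=CC[C@H](O[Si](CC)(CC)CC)[C@H]1C[C@H](Cl)[C@@H](O[Si](C)(C)C(C)(C)C)C[C@H]([C@H](Br)CC)O1
F10 | step 16 | (Z)-vinyl iodide: (2R,4S,5S,7R)-7-[(1R)-1-bromopropyl]-5-[(tert-butyldimethylsilyl)oxy]-4-chloro-2-[(1S,3Z)-4-iodo-1-[(triethylsilyl)oxy]but-3-en-1-yl]oxepane | I/C=C\C[C@H](O[Si](CC)(CC)CC)[C@H]1C[C@H](Cl)[C@@H](O[Si](C)(C)C(C)(C)C)C[C@H]([C@H](Br)CC)O1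
F11 | step 16 | silylated (Z)-enyne triethylsilyl ether | CC(C)[Si](C(C)C)(C(C)C)C#C/C=C\C[C@H](O[Si](CC)(CC)CC)[C@H]1C[C@H](Cl)[C@@H](O[Si](C)(C)C(C)(C)C)C[C@H]([C@H](Br)CC)O1
F12 | step 16 | (1S,3Z)-1-[(2R,4S,5S,7R)-7-[(1R)-1-bromopropyl]-5-[(tert-butyldimethylsilyl)oxy]-4-chlorooxepan-2-yl]-6-[tri(propan-2-yl)silyl]hex-3-en-5-yn-1-ol | CC(C)[Si](C(C)C)(C(C)C)C#C/C=C\C[C@H](O)[C@H]1C[C@H](Cl)[C@@H](O[Si](C)(C)C(C)(C)C)C[C@H]([C@H](Br)CC)O1
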